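The ring-fusion bond C1–C5 (guaiane numbering), shared by the cyclopentene and the cycloheptane, is made by a santonin-type photorearrangement. A cross-conjugated cyclohexadienone embedded in a decalin (ring A: C1–C5, C10; ring B: C5–C10) bonds C1 to C5, and the strained cyclopropane intermediate opens at C5–C10. One operation thus contracts ring A to the five-membered ring and expands ring B to the seven-membered ring, with C1 set by the angular methyl group. The precursor is a fully substituted 1,4-dien-3-one built by Robinson annulation in the enantiomeric eudesmane series; reductive transposition of the resulting enone then sets C5 and the C3=C4 olefin.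

Key step: step 13

Remark on the chemistry: atoms carry guaiane numbers throughout, also in the decalin precursors (C1/C5 ring fusion, C4 methyl-bearing olefinic carbon, C6 carbinol, C7 side-chain carbon, C9 acetoxy carbon, C10 methylidene carbon, C11 side-chain stereocentre); natural (−)-α-santonin has the opposite configuration at C7 and C11 and would lead to the mirror image, so the decalin is assembled de novo.

Step 1
Reactants: 1 (4R)-4-benzyl-3-propanoyl-1,3-oxazolidin-2-one; 2 3-iodoprop-1-ene (allyl iodide)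
Product: 3 (4R)-4-benzyl-3-[(2S)-2-methylpent-4-enoyl]-1,3-oxazolidin-2-one
Conditions: NaN(SiMe3)2, THF, −78 °C; then 2, −78 → −40 °C
Reagents that add atoms: none
Why: Evans alkylation, in which the chelated Z-enolate of the N-acyloxazolidinone is allylated on the face opposite the benzyl group, which sets C11 as (S).

Step 2
Reactants: 3 (4R)-4-benzyl-3-[(2S)-2-methylpent-4-enoyl]-1,3-oxazolidin-2-one
Product: 4 (2S)-2-methylpent-4-en-1-ol
Conditions: LiBH4, H2O (1 equiv), Et2O, 0 °C
Reagents that add atoms: none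
Why: Reductive cleavage of the imide with LiBH4 should release the primary alcohol without touching the α-stereocentre and return the auxiliary.

Step 3
Reactants: 4 (2S)-2-methylpent-4-en-1-ol; 5 1-(triphenyl-λ5-phosphanylidene)propan-2-one
Product: 7 (3E,5S)-5-methylocta-3,7-dien-2-one, via (2S)-2-methylpent-4-enal 6 (not isolated)
Conditions: Dess–Martin periodinane, CH2Cl2, 0 °C → rt; then 5, CH2Cl2, rt → 40 °C
Reagents that add atoms: none
Why: Dess–Martin oxidation gives the configurationally labile aldehyde, which is trapped at once by Wittig olefination with the stabilised ylide and should give the (E)-enone.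

Step 4
Reactants: 7 (3E,5S)-5-methylocta-3,7-dien-2-one; 8 diethyl propanedioate
Product: 11 5-[(2S)-pent-4-en-2-yl]cyclohexane-1,3-dione, via Michael adduct 9 (not isolated), via keto ester 10 (not isolated)
Conditions: NaOEt, EtOH, 0 °C → reflux; then aqueous NaOH, reflux; then aqueous HCl, 80 °C
Reagents that add atoms: none
Why: Michael addition of malonate, Dieckmann-type Claisen ring closure, saponification and decarboxylation form the classical route to 5-substituted cyclohexane-1,3-diones, in which C7 is not yet stereogenic and C11 is no longer acidic once the conjugate addition has occurred.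

Step 5
Reactants: 11 5-[(2S)-pent-4-en-2-yl]cyclohexane-1,3-dione; 12 pent-1-en-3-one
Product: 13 2-(3-oxopentyl)-5-[(2S)-pent-4-en-2-yl]cyclohexane-1,3-dione
Conditions: 12 (1.0 equiv), Et3N (cat.), EtOAc, rt
Reagents that add atoms: none
Why: Michael addition of the enolised dione through C2 (the future C10) to the vinyl ketone under amine catalysis should stop at the mono-adduct when one equivalent of acceptor is used.

Step 6
Reactants: 13 2-(3-oxopentyl)-5-[(2S)-pent-4-en-2-yl]cyclohexane-1,3-dione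
Product: 14 2-methyl-2-(3-oxopentyl)-5-[(2S)-pent-4-en-2-yl]cyclohexane-1,3-dione (methyl cis to the C5 substituent)
Conditions: MeI, K2CO3, acetone, reflux
Reagents that add atoms: iodomethane, CI
Why: C-alkylation of the 2-alkyl-1,3-dione enolate builds the quaternary carbon C10, the methyl group entering axially through a chair-like transition state and therefore cis to the equatorial side chain on C7, while the minor epimer and any O-methyl ether should be removable by chromatography.

Step 7
Reactants: 14 2-methyl-2-(3-oxopentyl)-5-[(2S)-pent-4-en-2-yl]cyclohexane-1,3-dione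
Product: 15 (3R,8aR)-5,8a-dimethyl-3-[(2S)-pent-4-en-2-yl]-3,4,8,8a-tetrahydronaphthalene-1,6(2H,7H)-dione
Conditions: D-phenylalanine (1 equiv), (1R)-camphor-10-sulfonic acid (0.5 equiv), DMF, 30 → 70 °C
Reagents that add atoms: none
Why: Hajos–Parrish–Eder–Sauer–Wiechert cyclodehydration, in which the enamine of the side-chain ketone attacks one of the two ring carbonyls (the future C5) under control of the amino acid, fixes the absolute configuration of C10 and, because methyl and side chain are cis, that of C7.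

Step 8
Reactants: 15 (3R,8aR)-5,8a-dimethyl-3-[(2S)-pent-4-en-2-yl]-3,4,8,8a-tetrahydronaphthalene-1,6(2H,7H)-dione
Product: 16 (4aR,5R,7R)-5-hydroxy-1,4a-dimethyl-7-[(2S)-pent-4-en-2-yl]-4,4a,5,6,7,8-hexahydronaphthalen-2(3H)-one
Conditions: NaBH4 (0.3 equiv), EtOH, −10 °C
Reagents that add atoms: none
Why: Chemoselective borohydride reduction of the saturated ketone beside the enone, with hydride delivered anti to the angular methyl group, should place the C9 hydroxyl cis to that methyl group (equatorial).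

Step 9
Reactants: 16 (4aR,5R,7R)-5-hydroxy-1,4a-dimethyl-7-[(2S)-pent-4-en-2-yl]-4,4a,5,6,7,8-hexahydronaphthalen-2(3H)-one
Product: 17 (1R,3R,8aR)-5,8a-dimethyl-6-oxo-3-[(2S)-pent-4-en-2-yl]-1,2,3,4,6,7,8,8a-octahydronaphthalen-1-yl acetate
Conditions: Ac2O, pyridine, 4-(dimethylamino)pyridine (cat.), CH2Cl2, rt
Reagents that add atoms: acetic anhydride, CC(=O)OC(C)=O
Why: Standard acylation installs at this early stage the acetate that the target carries at C9, so that no later differentiation of the two secondary alcohols is needed.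

Step 10
Reactants: 17 (1R,3R,8aR)-5,8a-dimethyl-6-oxo-3-[(2S)-pent-4-en-2-yl]-1,2,3,4,6,7,8,8a-octahydronaphthalen-1-yl acetate
Product: 19 (1R,3R,4S,8aR)-4-hydroxy-5,8a-dimethyl-6-oxo-3-[(2S)-pent-4-en-2-yl]-1,2,3,4,6,7,8,8a-octahydronaphthalen-1-yl acetate, via silyl dienol ether 18 (not isolated)
Conditions: Me3SiOTf, Et3N, CH2Cl2, 0 °C; then mCPBA (1.05 equiv), CH2Cl2, −20 °C; then dilute aqueous HCl, THF, 0 °C
Reagents that add atoms: 3-chloroperoxybenzoic acid, O=C(OO)c1cccc(Cl)c1
Why: Vinylogous Rubottom oxidation, in which the extended silyl dienol ether is attacked at its terminal C5=C6 bond axially on the face of the angular methyl group (the stereoelectronic preference known for 6-hydroxylation of 4-en-3-ones), should give the axial C6 alcohol cis to the C7 side chain.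

Step 11
Reactants: 19 (1R,3R,4S,8aR)-4-hydroxy-5,8a-dimethyl-6-oxo-3-[(2S)-pent-4-en-2-yl]-1,2,3,4,6,7,8,8a-octahydronaphthalen-1-yl acetate
Product: 20 (1R,3R,4S,8aR)-4-{[tert-butyl(dimethyl)silyl]oxy}-5,8a-dimethyl-6-oxo-3-[(2S)-pent-4-en-2-yl]-1,2,3,4,6,7,8,8a-octahydronaphthalen-1-yl acetate
Conditions: tBuMe2SiOTf, 2,6-lutidine, CH2Cl2, 0 °C
Reagents that add atoms: tert-butyldimethylsilyl trifluoromethanesulfonate, CC(C)(C)[Si](C)(C)OS(=O)(=O)C(F)(F)F
Why: Silylation with the reactive triflate protects the hindered axial alcohol for the oxidative, photochemical and dehydrating steps that follow.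

Step 12
Reactants: 20 (1R,3R,4S,8aR)-4-{[tert-butyl(dimethyl)silyl]oxy}-5,8a-dimethyl-6-oxo-3-[(2S)-pent-4-en-2-yl]-1,2,3,4,6,7,8,8a-octahydronaphthalen-1-yl acetate
Product: 21 (1R,3R,4S,8aR)-4-{[tert-butyl(dimethyl)silyl]oxy}-5,8a-dimethyl-6-oxo-3-[(2S)-pent-4-en-2-yl]-1,2,3,4,6,8a-hexahydronaphthalen-1-yl acetate
Conditions: DDQ, 1,4-dioxane, reflux
Reagents that add atoms: none
Why: Quinone dehydrogenation of the 4-en-3-one, with the γ-position blocked by the silyloxy group, should introduce the C1=C2 double bond and give the cross-conjugated 1,4-dien-3-one.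

Step 13
Reactants: 21 (1R,3R,4S,8aR)-4-{[tert-butyl(dimethyl)silyl]oxy}-5,8a-dimethyl-6-oxo-3-[(2S)-pent-4-en-2-yl]-1,2,3,4,6,8a-hexahydronaphthalen-1-yl acetate
Product: 22 (4S,5R,7R,8R,8aS)-4-{[tert-butyl(dimethyl)silyl]oxy}-8-hydroxy-3,8-dimethyl-2-oxo-5-[(2S)-pent-4-en-2-yl]-1,2,4,5,6,7,8,8a-octahydroazulen-7-yl acetate
Conditions: hν (medium-pressure mercury lamp, Pyrex filter), AcOH/H2O (1:1), 15 °C, under N2
Reagents that add atoms: water, O
Why: n→π* excitation of the dienone leads to β,β′-bonding between C1 and C5 and to a cyclopropyl oxyallyl zwitterion, which is protonated in the acidic medium; the strained cyclopropane then opens at C5–C10, the electron pair forming C4=C5 while C10 is captured by water (directly or through the antiperiplanar 9-acetoxy group), as in the conversion of santonin into isophotosantonic lactone (type A photorearrangement of 4,4-disubstituted cyclohexa-2,5-dienones in protic acid). The C1–C5 bond closes the five-membered ring by a formally disrotatory four-electron closure across ring A (first as the three-membered ring C1–C5–C10), and the seven-membered ring results from the ensuing shift of C5 from C10 to C1, that is by ring expansion of ring B. C1 is controlled by C10, because the cyclopropane can only form on the face that keeps ring B cis-fused to it, so H1 ends anti to the angular methyl group; C10 is attacked from the side opposite the departing C5, and its configuration is lost later. The step needs cleavage of C5–C10 in preference to C1–C10 (spiro ketone) and to the 1,4-shift that gives the lumiketone: the methyl group on C4 stabilises the charge developing there and directs the bond electrons into C4=C5, and the protic acid intercepts the zwitterion before it can rearrange.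

Step 14
Reactants: 22 (4S,5R,7R,8R,8aS)-4-{[tert-butyl(dimethyl)silyl]oxy}-8-hydroxy-3,8-dimethyl-2-oxo-5-[(2S)-pent-4-en-2-yl]-1,2,4,5,6,7,8,8a-octahydroazulen-7-yl acetate
Product: 25 (3aR,4S,5R,7R,8R,8aS)-4-{[tert-butyl(dimethyl)silyl]oxy}-8-hydroxy-3,8-dimethyl-5-[(2S)-pent-4-en-2-yl]-1,3a,4,5,6,7,8,8a-octahydroazulen-7-yl acetate, via tosylhydrazone 23 (not isolated), via allylic diazene 24 (not isolated)
Conditions: TsNHNH2, THF, 50 °C; then catecholborane (3 equiv), CHCl3, 0 °C; then NaOAc·3H2O, reflux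
Reagents that add atoms: none
Why: Reductive 1,3-transposition of the α,β-unsaturated tosylhydrazone, in which catecholborane delivers hydride to C3 from the face opposite C10 and the C6 silyloxy group and the derived allylic diazene passes its hydrogen suprafacially to C5 with loss of N2 (retro-ene), should move the double bond to C3=C4 and make the ring fusion trans.

Step 15
Reactants: 25 (3aR,4S,5R,7R,8R,8aS)-4-{[tert-butyl(dimethyl)silyl]oxy}-8-hydroxy-3,8-dimethyl-5-[(2S)-pent-4-en-2-yl]-1,3a,4,5,6,7,8,8a-octahydroazulen-7-yl acetate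
Product: 26 (3aR,4S,5R,7R,8aS)-4-{[tert-butyl(dimethyl)silyl]oxy}-3-methyl-8-methylidene-5-[(2S)-pent-4-en-2-yl]-1,3a,4,5,6,7,8,8a-octahydroazulen-7-yl acetate
Conditions: SOCl2, pyridine, −10 °C
Reagents that add atoms: none
Why: Dehydration of the tertiary alcohol through its chlorosulfite by anti elimination (E2) should give the exocyclic olefin, because H1 and H9 are both cis to the leaving group and only the methyl group offers an antiperiplanar hydrogen.

Step 16
Reactants: 26 (3aR,4S,5R,7R,8aS)-4-{[tert-butyl(dimethyl)silyl]oxy}-3-methyl-8-methylidene-5-[(2S)-pent-4-en-2-yl]-1,3a,4,5,6,7,8,8a-octahydroazulen-7-yl acetate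
Product: 27 (3aR,4S,5R,7R,8aS)-4-hydroxy-3-methyl-8-methylidene-5-[(2S)-pent-4-en-2-yl]-1,3a,4,5,6,7,8,8a-octahydroazulen-7-yl acetate
Conditions: HF·pyridine, pyridine, THF, 0 °C → rt
Reagents that add atoms: none
Why: Buffered fluoride cleavage of the silyl ether should free the C6 hydroxyl and leave the allylic acetate and the olefins untouched.

Step 17
Reactants: 27 (3aR,4S,5R,7R,8aS)-4-hydroxy-3-methyl-8-methylidene-5-[(2S)-pent-4-en-2-yl]-1,3a,4,5,6,7,8,8a-octahydroazulen-7-yl acetate; 28 2-methylbut-3-en-2-ol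
Product: 29 (3aR,4S,5R,7R,8aS)-4-hydroxy-5-[(2S,4E)-6-hydroxy-6-methylhept-4-en-2-yl]-3-methyl-8-methylidene-1,3a,4,5,6,7,8,8a-octahydroazulen-7-yl acetate (CNP0312076.1)
Conditions: RuCl2(=CHPh)(PCy3)(H2IMes) (second-generation Grubbs catalyst, 5 mol %), 28 (10 equiv), CH2Cl2, 40 °C
Reagents that add atoms: none
Why: Olefin cross-metathesis of the only monosubstituted alkene with the tertiary allylic alcohol should give the (E)-disubstituted olefin, the 1,1-disubstituted and trisubstituted ring olefins being unreactive toward the catalyst.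

Compound list
1 | (4R)-4-benzyl-3-propanoyl-1,3-oxazolidin-2-one | CCC(=O)N1[C@H](Cc2ccccc2)COC1=O | starting material
2 | 3-iodoprop-1-ene (allyl iodide) | C=CCI | starting material
3 | (4R)-4-benzyl-3-[(2S)-2-methylpent-4-enoyl]-1,3-oxazolidin-2-one | C=CC[C@H](C)C(=O)N1[C@H](Cc2ccccc2)COC1=O | intermediate
4 | (2S)-2-methylpent-4-en-1-ol | C=CC[C@H](C)CO | intermediate
5 | 1-(triphenyl-λ5-phosphanylidene)propan-2-one | CC(=O)C=P(c1ccccc1)(c1ccccc1)c1ccccc1 | starting material
6 | (2S)-2-methylpent-4-enal | C=CC[C@H](C)C=O | intermediate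
7 | (3E,5S)-5-methylocta-3,7-dien-2-one | C=CC[C@H](C)/C=C/C(C)=O | intermediate
8 | diethyl propanedioate (diethyl malonate) | CCOC(=O)CC(=O)OCC | starting material
9 | diethyl 2-[(5S)-5-methyl-2-oxooct-7-en-4-yl]propanedioate (both C4 epimers) | CCOC(=O)C(C(=O)OCC)C(CC(C)=O)[C@@H](C)CC=C | intermediate
10 | ethyl 2,4-dioxo-6-[(2S)-pent-4-en-2-yl]cyclohexane-1-carboxylate (formed as its sodium enolate, ring centres unassigned) | CCOC(=O)C1C(=O)CC(=O)CC1[C@@H](C)CC=C | intermediate
11 | 5-[(2S)-pent-4-en-2-yl]cyclohexane-1,3-dione | O=C1CC(=O)CC(C1)[C@@H](C)CC=C | intermediate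
12 | pent-1-en-3-one (ethyl vinyl ketone) | CCC(=O)C=C | starting material
13 | 2-(3-oxopentyl)-5-[(2S)-pent-4-en-2-yl]cyclohexane-1,3-dione (enolised, C2 configurationally labile) | CCC(=O)CCC1C(=O)CC(CC1=O)[C@@H](C)CC=C | intermediate
14 | 2-methyl-2-(3-oxopentyl)-5-[(2S)-pent-4-en-2-yl]cyclohexane-1,3-dione, methyl cis to the C5 substituent | CCC(=O)CC[C@]1(C)C(=O)C[C@H](CC1=O)[C@@H](C)CC=C | intermediate
15 | (3R,8aR)-5,8a-dimethyl-3-[(2S)-pent-4-en-2-yl]-3,4,8,8a-tetrahydronaphthalene-1,6(2H,7H)-dione | C[C@@]12CCC(=O)C(C)=C1C[C@@H]([C@@H](C)CC=C)CC2=O | intermediate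
16 | (4aR,5R,7R)-5-hydroxy-1,4a-dimethyl-7-[(2S)-pent-4-en-2-yl]-4,4a,5,6,7,8-hexahydronaphthalen-2(3H)-one | C[C@@]12CCC(=O)C(C)=C1C[C@@H]([C@@H](C)CC=C)C[C@H]2O | intermediate
17 | (1R,3R,8aR)-5,8a-dimethyl-6-oxo-3-[(2S)-pent-4-en-2-yl]-1,2,3,4,6,7,8,8a-octahydronaphthalen-1-yl acetate | C[C@@]12CCC(=O)C(C)=C1C[C@@H]([C@@H](C)CC=C)C[C@H]2OC(C)=O | intermediate
18 | (1R,3R,8aR)-5,8a-dimethyl-3-[(2S)-pent-4-en-2-yl]-6-[(trimethylsilyl)oxy]-1,2,3,7,8,8a-hexahydronaphthalen-1-yl acetate | C[C@@]12CCC(O[Si](C)(C)C)=C(C)C1=C[C@@H]([C@@H](C)CC=C)C[C@H]2OC(C)=O | intermediate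
19 | (1R,3R,4S,8aR)-4-hydroxy-5,8a-dimethyl-6-oxo-3-[(2S)-pent-4-en-2-yl]-1,2,3,4,6,7,8,8a-octahydronaphthalen-1-yl acetate | C[C@@]12CCC(=O)C(C)=C1[C@@H](O)[C@@H]([C@@H](C)CC=C)C[C@H]2OC(C)=O | intermediate
20 | (1R,3R,4S,8aR)-4-{[tert-butyl(dimethyl)silyl]oxy}-5,8a-dimethyl-6-oxo-3-[(2S)-pent-4-en-2-yl]-1,2,3,4,6,7,8,8a-octahydronaphthalen-1-yl acetate | C[C@@]12CCC(=O)C(C)=C1[C@@H](O[Si](C)(C)C(C)(C)C)[C@@H]([C@@H](C)CC=C)C[C@H]2OC(C)=O | intermediate
21 | (1R,3R,4S,8aR)-4-{[tert-butyl(dimethyl)silyl]oxy}-5,8a-dimethyl-6-oxo-3-[(2S)-pent-4-en-2-yl]-1,2,3,4,6,8a-hexahydronaphthalen-1-yl acetate | C[C@@]12C=CC(=O)C(C)=C1[C@@H](O[Si](C)(C)C(C)(C)C)[C@@H]([C@@H](C)CC=C)C[C@H]2OC(C)=O | intermediate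
22 | (4S,5R,7R,8R,8aS)-4-{[tert-butyl(dimethyl)silyl]oxy}-8-hydroxy-3,8-dimethyl-2-oxo-5-[(2S)-pent-4-en-2-yl]-1,2,4,5,6,7,8,8a-octahydroazulen-7-yl acetate | C[C@@]1(O)[C@H]2CC(=O)C(C)=C2[C@@H](O[Si](C)(C)C(C)(C)C)[C@@H]([C@@H](C)CC=C)C[C@H]1OC(C)=O | intermediate
23 | 4-methylbenzenesulfonylhydrazone of 22 at C3 (C=N geometry of no consequence) | C[C@@]1(O)[C@H]2CC(=NNS(=O)(=O)c3ccc(C)cc3)C(C)=C2[C@@H](O[Si](C)(C)C(C)(C)C)[C@@H]([C@@H](C)CC=C)C[C@H]1OC(C)=O | intermediate
24 | allylic diazene at C3 (N=NH on the face of C10, new hydrogen on the opposite face) | C[C@@]1(O)[C@H]2C[C@@H](N=N)C(C)=C2[C@@H](O[Si](C)(C)C(C)(C)C)[C@@H]([C@@H](C)CC=C)C[C@H]1OC(C)=O | intermediate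
25 | (3aR,4S,5R,7R,8R,8aS)-4-{[tert-butyl(dimethyl)silyl]oxy}-8-hydroxy-3,8-dimethyl-5-[(2S)-pent-4-en-2-yl]-1,3a,4,5,6,7,8,8a-octahydroazulen-7-yl acetate | C[C@@]1(O)[C@H]2CC=C(C)[C@@H]2[C@@H](O[Si](C)(C)C(C)(C)C)[C@@H]([C@@H](C)CC=C)C[C@H]1OC(C)=O | intermediate
26 | (3aR,4S,5R,7R,8aS)-4-{[tert-butyl(dimethyl)silyl]oxy}-3-methyl-8-methylidene-5-[(2S)-pent-4-en-2-yl]-1,3a,4,5,6,7,8,8a-octahydroazulen-7-yl acetate | C=C1[C@H]2CC=C(C)[C@@H]2[C@@H](O[Si](C)(C)C(C)(C)C)[C@@H]([C@@H](C)CC=C)C[C@H]1OC(C)=O | intermediate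
27 | (3aR,4S,5R,7R,8aS)-4-hydroxy-3-methyl-8-methylidene-5-[(2S)-pent-4-en-2-yl]-1,3a,4,5,6,7,8,8a-octahydroazulen-7-yl acetate | C=C1[C@H]2CC=C(C)[C@@H]2[C@@H](O)[C@@H]([C@@H](C)CC=C)C[C@H]1OC(C)=O | intermediate
28 | 2-methylbut-3-en-2-ol | C=CC(C)(C)O | starting material
29 | (3aR,4S,5R,7R,8aS)-4-hydroxy-5-[(2S,4E)-6-hydroxy-6-methylhept-4-en-2-yl]-3-methyl-8-methylidene-1,3a,4,5,6,7,8,8a-octahydroazulen-7-yl acetate (CNP0312076.1) | C=C1[C@H]2CC=C(C)[C@@H]2[C@@H](O)[C@@H]([C@@H](C)C/C=C/C(C)(C)O)C[C@H]1OC(C)=O | target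

Total step count: 17 steps. Longest linear sequence: 17 steps (from 1 to 29).

Steps most likely to fail

Step 13 (photorearrangement). The 9-acetoxy group lies antiperiplanar to the C5–C10 bond that breaks and is expected to take part in the capture of C10 as a bridging acetoxonium ion. When that ion is hydrolysed the acetyl group can end up on either oxygen, so the regiochemistry of the capture is not secured. Fallback from 21: the crude photolysate, 22 together with the acetyl-migrated isomer F1, would be methanolysed (K2CO3, MeOH, 0 °C) to the 9,10-diol F2. The secondary hydroxyl alone would then be re-acetylated (Ac2O, pyridine, 0 °C, no acyl-transfer catalyst, the tertiary alcohol being inert), which comes back at 22. The sequence then no longer depends on where the acetyl group sits after the rearrangement.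

Step 7 (desymmetrising aldol). The enamine formed with the amino acid may discriminate poorly between the two ring carbonyls, the side-chain stereocentre being too remote to help. That would give 15 mixed with the diastereomer of opposite ring configuration. Fallback from 14: cyclodehydration with an achiral amine (pyrrolidine, AcOH, toluene, reflux with removal of water) would give 15 and the (3S,8aS)-diastereomer F3 without any catalyst control. Because C11 is already fixed, the two are diastereomers and would be separated by chromatography or crystallisation, coming back at 15.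

Step 15 (dehydration). Ionisation of the chlorosulfite to the tertiary C10 cation, possibly assisted by the neighbouring acetate, would replace the anti elimination by a cationic one and erode the regioselectivity toward the ring olefins. Fallback from 25: methanolysis (K2CO3, MeOH) would give the trans-9,10-diol F4, and mesylation of its secondary hydroxyl (MsCl, Et3N, CH2Cl2, 0 °C) the C9 methanesulfonate F5. Treatment with K2CO3 in MeOH would close the 9,10-epoxide F6 by attack of the C10 alkoxide with inversion at C9. Base-induced isomerisation of the epoxide with LiNEt2 (Et2O, reflux, abstraction of a methyl proton) would give the exocyclic allylic alcohol F7, the C9 epimer. Mitsunobu esterification with acetic acid (PPh3, diisopropyl azodicarboxylate, THF) inverts C9 and comes back at 26.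

Further compounds
F1 | step 13 | acetyl-migrated isomer of 22 (C10 acetate, free C9 hydroxyl) | C[C@@]1(OC(C)=O)[C@H]2CC(=O)C(C)=C2[C@@H](O[Si](C)(C)C(C)(C)C)[C@@H]([C@@H](C)CC=C)C[C@H]1O
F2 | step 13 | 9,10-diol corresponding to 22 | C[C@@]1(O)[C@H]2CC(=O)C(C)=C2[C@@H](O[Si](C)(C)C(C)(C)C)[C@@H]([C@@H](C)CC=C)C[C@H]1O
F3 | step 7 | (3S,8aS)-5,8a-dimethyl-3-[(2S)-pent-4-en-2-yl]-3,4,8,8a-tetrahydronaphthalene-1,6(2H,7H)-dione | C[C@]12CCC(=O)C(C)=C1C[C@H]([C@@H](C)CC=C)CC2=O
F4 | step 15 | 9,10-diol corresponding to 25 (hydroxyls trans) | C[C@@]1(O)[C@H]2CC=C(C)[C@@H]2[C@@H](O[Si](C)(C)C(C)(C)C)[C@@H]([C@@H](C)CC=C)C[C@H]1O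
F5 | step 15 | C9 methanesulfonate of F4 | C[C@@]1(O)[C@H]2CC=C(C)[C@@H]2[C@@H](O[Si](C)(C)C(C)(C)C)[C@@H]([C@@H](C)CC=C)C[C@H]1OS(C)(=O)=O
F6 | step 15 | 9,10-epoxide (oxygen on the face of the former C10 hydroxyl, C9 inverted) | C[C@@]12[C@H]3CC=C(C)[C@@H]3[C@@H](O[Si](C)(C)C(C)(C)C)[C@@H]([C@@H](C)CC=C)C[C@@H]1O2
F7 | step 15 | (3aR,4S,5R,7S,8aS)-4-{[tert-butyl(dimethyl)silyl]oxy}-3-methyl-8-methylidene-5-[(2S)-pent-4-en-2-yl]-1,3a,4,5,6,7,8,8a-octahydroazulen-7-ol | C=C1[C@H]2CC=C(C)[C@@H]2[C@@H](O[Si](C)(C)C(C)(C)C)[C@@H]([C@@H](C)CC=C)C[C@@H]1O
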